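**Plan**

- Retrosynthesis: the 2H-pyran ring is cut first, at the C3'–CH= bond and the O2'–C(CH3)2 bond, back to a 2'-O-(1,1-dimethylpropargyl) ether. Next come the O2'–C ether bond, the C3–C1' bond (3-iodochromone + arylboronate), the C8–prenyl bond (back to a 5-O-prenyl ether), and O1–C2/C2–C3 of the pyranone (back to an o-hydroxyacetophenone and a C1 unit).
- Forward: the A ring comes from phloroacetophenone; the pyranone ring is closed by enaminone iodocyclisation; the prenyl group is moved O5→C6→C8 by a para-Claisen–Cope rearrangement; the B ring is joined by Suzuki coupling; the 2H-pyran ring is closed last; two MOM groups are removed at the end.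
- Enabling feature: O2' of the B ring has exactly one free ortho carbon (C3'; C1' carries the chromone), and the pyran ring O2'–C(CH3)2–CH=CH–C3' is the atom set of a 1,1-dimethylpropargyl group on O2'. Its last bond-forming event, oxa-6π closure of an o-quinone methide, is the one assumed in the biosynthesis of such pyran rings.
- Stereochemistry: the target has no stereocentre; the only stereo-element, the cis ring alkene, is fixed by the ring.

Key step: step 10

Remark: the target is achiral (no stereocentre), so "single enantiomer" is taken to mean the single compound drawn and no enantiocontrol is needed.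

**Route**

Step 1
Reactants: 1 1-(2,4,6-trihydroxyphenyl)ethan-1-one
Product: 2 1-[2,6-dihydroxy-4-(methoxymethoxy)phenyl]ethan-1-one
Conditions: MOMCl (1.05 equiv), i-Pr2NEt, CH2Cl2/THF, 0 °C
Reagents that add atoms: chloromethyl methyl ether, COCCl
Why: The 4-OH para to the acetyl group is the only hydroxyl not held in a hydrogen bond to the carbonyl and is the most acidic, so one equivalent of MOMCl under amine base should etherify it selectively (selective O-alkylation of a phloroacetophenone).

Step 2
Reactants: 2 1-[2,6-dihydroxy-4-(methoxymethoxy)phenyl]ethan-1-one; 3 1-bromo-3-methylbut-2-ene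
Product: 4 1-[2-hydroxy-4-(methoxymethoxy)-6-(3-methylbut-2-en-1-yloxy)phenyl]ethan-1-one
Conditions: K2CO3, acetone, 55 °C
Reagents that add atoms: none
Why: Williamson etherification of one of the two equivalent hydroxyls; after the first alkylation the remaining OH is locked in a strong hydrogen bond to C=O and should resist a second alkylation, which keeps the phenol needed for ring closure.

Step 3
Reactants: 4 1-[2-hydroxy-4-(methoxymethoxy)-6-(3-methylbut-2-en-1-yloxy)phenyl]ethan-1-one; 5 N,N-dimethylformamide dimethyl acetal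
Product: 7 3-iodo-7-(methoxymethoxy)-5-(3-methylbut-2-en-1-yloxy)-4H-chromen-4-one, via enaminone 6 (not isolated)
Conditions: DMF-DMA, toluene, 90 °C; concentrate; then I2, pyridine, CHCl3, 0 °C → rt
Reagents that add atoms: iodine, II
Why: Condensation of the methyl ketone with the amide acetal gives the enaminone, and iodine then triggers 6-endo attack of the phenol on the β-carbon with loss of dimethylamine and α-iodination (enaminone iodocyclisation to a 3-iodochromone); the prenyl ether has no neighbouring nucleophile and should stay untouched.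

Step 4
Reactants: 7 3-iodo-7-(methoxymethoxy)-5-(3-methylbut-2-en-1-yloxy)-4H-chromen-4-one
Product: 9 5-hydroxy-3-iodo-7-(methoxymethoxy)-8-(3-methylbut-2-en-1-yl)-4H-chromen-4-one, via ortho-Claisen dienone 8 (not isolated)
Conditions: Eu(fod)3 (10 mol%), NaHCO3, PhCl, 85 °C
Reagents that add atoms: none
Why: Eu(III) chelated between C4=O and O5 should catalyse the aromatic Claisen shift of the prenyl group to C6 (the only ortho carbon bearing H), and the dienone then undergoes a Cope shift to C8 before it can enolise, so the prenyl group arrives un-inverted at the carbon para to O5 (europium-catalysed para-Claisen–Cope rearrangement of 5-prenyloxy chromones and flavonoids).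

Step 5
Reactants: 10 3-hydroxyphenyl benzoate
Product: 11 3-(methoxymethoxy)phenyl benzoate
Conditions: MOMCl, i-Pr2NEt, CH2Cl2, 0 °C → rt
Reagents that add atoms: chloromethyl methyl ether, COCCl
Why: Routine O-alkylation of the single free phenol; the benzoate on the other oxygen keeps the two resorcinol oxygens differentiated.

Step 6
Reactants: 11 3-(methoxymethoxy)phenyl benzoate
Product: 13 2-bromo-5-(methoxymethoxy)phenol, via bromo benzoate 12 (not isolated)
Conditions: NBS (1.0 equiv), MeCN, 0 °C → rt; aq. Na2S2O3 wash; then K2CO3, MeOH, rt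
Reagents that add atoms: N-bromosuccinimide, O=C1CCC(=O)N1Br
Why: With one oxygen attenuated as the benzoate, the MOM ether is the stronger director and electrophilic bromination should go para to it (ortho to the ester), after which methanolysis of the aryl ester frees the phenol next to bromine.

Step 7
Reactants: 13 2-bromo-5-(methoxymethoxy)phenol
Product: 14 5-(methoxymethoxy)-2-(4,4,5,5-tetramethyl-1,3,2-dioxaborolan-2-yl)phenol
Conditions: B2pin2, Pd(dppf)Cl2·CH2Cl2 (3 mol%), KOAc, 1,4-dioxane, 90 °C
Reagents that add atoms: bis(pinacolato)diboron, CC1(C)OB(OC1(C)C)B1OC(C)(C)C(C)(C)O1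
Why: Miyaura borylation of an aryl bromide; the weak acetate base tolerates the free ortho phenol and the MOM ether.

Step 8
Reactants: 9 5-hydroxy-3-iodo-7-(methoxymethoxy)-8-(3-methylbut-2-en-1-yl)-4H-chromen-4-one; 14 5-(methoxymethoxy)-2-(4,4,5,5-tetramethyl-1,3,2-dioxaborolan-2-yl)phenol
Product: 15 5-hydroxy-3-[2-hydroxy-4-(methoxymethoxy)phenyl]-7-(methoxymethoxy)-8-(3-methylbut-2-en-1-yl)-4H-chromen-4-one
Conditions: Pd(dppf)Cl2·CH2Cl2 (5 mol%), K2CO3, 1,4-dioxane/H2O (4:1), 80 °C
Reagents that add atoms: none
Why: Suzuki–Miyaura coupling of a 3-iodochromone with an arylboronate is the standard isoflavone assembly; oxidative addition into the C–I bond is fast, and the chelated 5-OH and the free 2'-OH are tolerated under aqueous carbonate.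

Step 9
Reactants: 15 5-hydroxy-3-[2-hydroxy-4-(methoxymethoxy)phenyl]-7-(methoxymethoxy)-8-(3-methylbut-2-en-1-yl)-4H-chromen-4-one; 16 3-chloro-3-methylbut-1-yne
Product: 17 5-hydroxy-7-(methoxymethoxy)-3-[4-(methoxymethoxy)-2-(2-methylbut-3-yn-2-yloxy)phenyl]-8-(3-methylbut-2-en-1-yl)-4H-chromen-4-one
Conditions: DBU, CuCl2·2H2O (1 mol%), MeCN, 0 °C → rt
Reagents that add atoms: none
Why: Copper-catalysed propargylic etherification of a phenol with a tertiary propargylic chloride (via a copper acetylide/allenylidene); the 2'-OH is the only unchelated phenol, while the 5-OH locked to C4=O should react much more slowly.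

Step 10
Reactants: 17 5-hydroxy-7-(methoxymethoxy)-3-[4-(methoxymethoxy)-2-(2-methylbut-3-yn-2-yloxy)phenyl]-8-(3-methylbut-2-en-1-yl)-4H-chromen-4-one
Product: 20 5-hydroxy-7-(methoxymethoxy)-3-[5-(methoxymethoxy)-2,2-dimethyl-2H-chromen-8-yl]-8-(3-methylbut-2-en-1-yl)-4H-chromen-4-one, via allenylphenol 18 (not isolated), via ortho-quinone methide 19 (not isolated)
Conditions: o-xylene (0.05 M), 140 °C, N2
Reagents that add atoms: none
Why: Heating triggers a [3,3] aryl propargyl Claisen shift from O2' to C3' (the keto form enolises to allenylphenol 18), a [1,5]-H shift from the phenolic O–H to the central allene carbon then gives the (Z)-o-quinone methide 19, and thermal disrotatory oxa-6π electrocyclisation forms the O2'–C(CH3)2 bond. The closest known reaction is the thermal conversion of aryl 1,1-dimethylpropargyl ethers into 2,2-dimethyl-2H-chromenes, and the final electrocyclisation is the ring-forming event assumed in the biosynthesis of such pyran rings. The one ring closed, the 2H-pyran, is closed by this 6π electrocyclisation (formally a 6-endo O–C closure on the dienone), after the C3'–CH bond has been made by the sigmatropic shift. No stereocentre is created, because the new sp3 carbon carries two methyl groups, and the ring alkene is necessarily cis. The step needs site selectivity for C3' and chemoselectivity against the C8 prenyl group and the chelated 5-OH: C1' is quaternary, so only the shift to C3' can rearomatise, the O–H needed for the hydrogen shift is delivered next to the allene by the rearrangement itself, and the gem-dimethyl group lowers the required temperature to about 140 °C, where MOM ethers, the prenyl group and the pyranone should be inert.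

Step 11
Reactants: 20 5-hydroxy-7-(methoxymethoxy)-3-[5-(methoxymethoxy)-2,2-dimethyl-2H-chromen-8-yl]-8-(3-methylbut-2-en-1-yl)-4H-chromen-4-one
Product: 21 5,7-dihydroxy-3-(5-hydroxy-2,2-dimethyl-2H-chromen-8-yl)-8-(3-methylbut-2-en-1-yl)-4H-chromen-4-one
Conditions: 3 M aq. HCl, MeOH/THF, 45 °C
Reagents that add atoms: none
Why: Acid-catalysed methanolysis of the two MOM acetals (transacetalisation to dimethoxymethane) at moderate temperature, conditions under which prenyl groups and 2,2-dimethylchromenes of related isoflavones usually survive.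

**Compound list**

1 | 1-(2,4,6-trihydroxyphenyl)ethan-1-one (phloroacetophenone) | CC(=O)c1c(O)cc(O)cc1O | starting material
2 | 1-[2,6-dihydroxy-4-(methoxymethoxy)phenyl]ethan-1-one | CC(=O)c1c(O)cc(OCOC)cc1O | intermediate
3 | 1-bromo-3-methylbut-2-ene (prenyl bromide) | CC(C)=CCBr | starting material
4 | 1-[2-hydroxy-4-(methoxymethoxy)-6-(3-methylbut-2-en-1-yloxy)phenyl]ethan-1-one | CC(=O)c1c(O)cc(OCOC)cc1OCC=C(C)C | intermediate
5 | N,N-dimethylformamide dimethyl acetal | COC(OC)N(C)C | starting material
6 | (E)-3-(dimethylamino)-1-[2-hydroxy-4-(methoxymethoxy)-6-(3-methylbut-2-en-1-yloxy)phenyl]prop-2-en-1-one (enaminone, not isolated) | CN(C)/C=C/C(=O)c1c(O)cc(OCOC)cc1OCC=C(C)C | intermediate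
7 | 3-iodo-7-(methoxymethoxy)-5-(3-methylbut-2-en-1-yloxy)-4H-chromen-4-one | COCOc1cc(OCC=C(C)C)c2c(=O)c(I)coc2c1 | intermediate
8 | 3-iodo-7-(methoxymethoxy)-6-(2-methylbut-3-en-2-yl)-6H-chromene-4,5-dione (ortho-Claisen dienone, racemic at C6, not isolated) | C=CC(C)(C)C1C(OCOC)=CC2=C(C1=O)C(=O)C(I)=CO2 | intermediate
9 | 5-hydroxy-3-iodo-7-(methoxymethoxy)-8-(3-methylbut-2-en-1-yl)-4H-chromen-4-one | CC(C)=CCc1c(OCOC)cc(O)c2c(=O)c(I)coc12 | intermediate
10 | 3-hydroxyphenyl benzoate (resorcinol monobenzoate) | O=C(Oc1cccc(O)c1)c1ccccc1 | starting material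
11 | 3-(methoxymethoxy)phenyl benzoate | COCOc1cccc(OC(=O)c2ccccc2)c1 | intermediate
12 | 2-bromo-5-(methoxymethoxy)phenyl benzoate (bromo benzoate, not isolated) | COCOc1ccc(Br)c(OC(=O)c2ccccc2)c1 | intermediate
13 | 2-bromo-5-(methoxymethoxy)phenol | COCOc1ccc(Br)c(O)c1 | intermediate
14 | 5-(methoxymethoxy)-2-(4,4,5,5-tetramethyl-1,3,2-dioxaborolan-2-yl)phenol | COCOc1ccc(B2OC(C)(C)C(C)(C)O2)c(O)c1 | intermediate
15 | 5-hydroxy-3-[2-hydroxy-4-(methoxymethoxy)phenyl]-7-(methoxymethoxy)-8-(3-methylbut-2-en-1-yl)-4H-chromen-4-one | CC(C)=CCc1c(OCOC)cc(O)c2c(=O)c(-c3ccc(OCOC)cc3O)coc12 | intermediate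
16 | 3-chloro-3-methylbut-1-yne | CC(C)(Cl)C#C | starting material
17 | 5-hydroxy-7-(methoxymethoxy)-3-[4-(methoxymethoxy)-2-(2-methylbut-3-yn-2-yloxy)phenyl]-8-(3-methylbut-2-en-1-yl)-4H-chromen-4-one | CC(C)=CCc1c(OCOC)cc(O)c2c(=O)c(-c3ccc(OCOC)cc3OC(C)(C)C#C)coc12 | intermediate
18 | 5-hydroxy-3-[2-hydroxy-4-(methoxymethoxy)-3-(3-methylbuta-1,2-dien-1-yl)phenyl]-7-(methoxymethoxy)-8-(3-methylbut-2-en-1-yl)-4H-chromen-4-one (allenylphenol, not isolated) | CC(C)=CCc1c(OCOC)cc(O)c2c(=O)c(-c3ccc(OCOC)c(C=C=C(C)C)c3O)coc12 | intermediate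
19 | 5-hydroxy-7-(methoxymethoxy)-3-[(5Z)-4-(methoxymethoxy)-5-(3-methylbut-2-en-1-ylidene)-6-oxocyclohexa-1,3-dien-1-yl]-8-(3-methylbut-2-en-1-yl)-4H-chromen-4-one (ortho-quinone methide, not isolated) | CC(C)=CCc1c(OCOC)cc(O)c2c(=O)c(C3=CC=C(OCOC)/C(=C/C=C(C)C)C3=O)coc12 | intermediate
20 | 5-hydroxy-7-(methoxymethoxy)-3-[5-(methoxymethoxy)-2,2-dimethyl-2H-chromen-8-yl]-8-(3-methylbut-2-en-1-yl)-4H-chromen-4-one | CC(C)=CCc1c(OCOC)cc(O)c2c(=O)c(-c3ccc(OCOC)c4c3OC(C)(C)C=C4)coc12 | intermediate
21 | 5,7-dihydroxy-3-(5-hydroxy-2,2-dimethyl-2H-chromen-8-yl)-8-(3-methylbut-2-en-1-yl)-4H-chromen-4-one | CC(C)=CCc1c(O)cc(O)c2c(=O)c(-c3ccc(O)c4c3OC(C)(C)C=C4)coc12 | target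

**Count**

Total steps: 11. Longest linear sequence: 8 (steps 1–4 and 8–11); steps 5–7 make the B-ring partner in a side branch.

**Steps most likely to fail, with fallbacks**

Step 9. O-Alkylation of the hindered 2'-phenol by a tertiary propargylic electrophile may be slow, so that elimination of 16 and alkylation of the chelated 5-OH compete. The fallback skips the ether and reaches the pyran ring by condensation instead of rearrangement. It sets out from 15 and comes back at 20. 15 is heated with 1,1-diethoxy-3-methylbut-2-ene and 3-picoline in xylene at 140 °C. Ortho C-alkylation at C3' by the activated acetal and loss of ethanol should give the same o-quinone methide 19, which closes to 20 by the same oxa-6π electrocyclisation. No new isolable compound arises (F0).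

Step 4. The rearrangement may stop after the first [3,3] shift, since enolisation of dienone 8 gives the 6-(1,1-dimethylallyl) isomer, or the allylic ether may ionise so that the prenyl group is lost. The fallback puts the prenyl group on carbon before the pyranone ring exists. It sets out from 1 and comes back at 9. 1 is C-prenylated with 3 (DBU, THF, 0 °C → rt) to 1-[2,4,6-trihydroxy-3-(3-methylbut-2-en-1-yl)phenyl]ethan-1-one F1. MOMCl/i-Pr2NEt should etherify the 4-OH and the less hindered 6-OH to give 1-[2-hydroxy-4,6-bis(methoxymethoxy)-3-(3-methylbut-2-en-1-yl)phenyl]ethan-1-one F2. Acetal 5 converts this into (E)-3-(dimethylamino)-1-[2-hydroxy-4,6-bis(methoxymethoxy)-3-(3-methylbut-2-en-1-yl)phenyl]prop-2-en-1-one F3, which I2/pyridine closes to 3-iodo-5,7-bis(methoxymethoxy)-8-(3-methylbut-2-en-1-yl)-4H-chromen-4-one F4. Brief acid methanolysis (HCl in MeOH, 0 °C → rt, stopped early), in which the MOM group peri to C4=O should cleave first, returns to 9.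

Step 8. Protodeboronation of the electron-rich o-hydroxyarylboronate 14 in aqueous base may outrun transmetalation, and the base may open the iodochromone. The fallback is a base-free Stille coupling of an ester-protected stannane. It sets out from 12, which is then isolated after the bromination instead of being methanolysed, and comes back at 15. 12 is stannylated (Me3SnSnMe3, Pd(PPh3)4, toluene, 100 °C) to 5-(methoxymethoxy)-2-(trimethylstannyl)phenyl benzoate F5. Stille coupling with 9 (Pd2(dba)3, AsPh3, CuI, DMF, 60 °C) should give 2-[5-hydroxy-7-(methoxymethoxy)-8-(3-methylbut-2-en-1-yl)-4-oxo-4H-chromen-3-yl]-5-(methoxymethoxy)phenyl benzoate F6. K2CO3 in MeOH at rt then removes the benzoate and gives 15.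

**Further compounds**

F0 | step 9 | none | none
F1 | step 4 | 1-[2,4,6-trihydroxy-3-(3-methylbut-2-en-1-yl)phenyl]ethan-1-one | CC(=O)c1c(O)cc(O)c(CC=C(C)C)c1O
F2 | step 4 | 1-[2-hydroxy-4,6-bis(methoxymethoxy)-3-(3-methylbut-2-en-1-yl)phenyl]ethan-1-one | CC(=O)c1c(OCOC)cc(OCOC)c(CC=C(C)C)c1O
F3 | step 4 | (E)-3-(dimethylamino)-1-[2-hydroxy-4,6-bis(methoxymethoxy)-3-(3-methylbut-2-en-1-yl)phenyl]prop-2-en-1-one | CN(C)/C=C/C(=O)c1c(OCOC)cc(OCOC)c(CC=C(C)C)c1O
F4 | step 4 | 3-iodo-5,7-bis(methoxymethoxy)-8-(3-methylbut-2-en-1-yl)-4H-chromen-4-one | CC(C)=CCc1c(OCOC)cc(OCOC)c2c(=O)c(I)coc12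
F5 | step 8 | 5-(methoxymethoxy)-2-(trimethylstannyl)phenyl benzoate | COCOc1ccc([Sn](C)(C)C)c(OC(=O)c2ccccc2)c1
F6 | step 8 | 2-[5-hydroxy-7-(methoxymethoxy)-8-(3-methylbut-2-en-1-yl)-4-oxo-4H-chromen-3-yl]-5-(methoxymethoxy)phenyl benzoate | CC(C)=CCc1c(OCOC)cc(O)c2c(=O)c(-c3ccc(OCOC)cc3OC(=O)c4ccccc4)coc12
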